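If each chain begun costs one initiator, I can keep the books on the initiator.

the same everywhere: transfer agent 0.130 mM; initiator 99 µM; time 40 min
- grey: free monomer 0.013 M
- red: free monomer 0.0060 M

    free monomer + initiator → living end + monomer in chains (k1 = 22 L mol⁻¹ min⁻¹)
    free monomer + living end → monomer in chains + living end, rate k2*[living end]*[free monomer] (k2 = 220 L mol⁻¹ min⁻¹)
    living end + transfer agent → dead chain (k3 = 940 L mol⁻¹ min⁻¹)

1. which of the two ends with the longer chains by the average number of monomer units in a chain (chains begun, living or dead) ("neither" if they lie within 10%) (grey / red / neither)
2. average number of monomer units in a chain (chains begun, living or dead) at the end, grey
3. average number of monomer units in a chain (chains begun, living or dead) at the end, red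

- the average divides the monomer in chains by the number of chains begun, living and dead together
- run time (grey): 40 min

I count initiator, with 99 µM charged against 0.130 mM of transfer agent. The first entry is chains begun. With free monomer held at its charge, initiator has a half-life of 2.42 min in grey and 5.25 min in red, well inside the run. So I book nearly all of it as chains begun. The length is then the feed ratio, free monomer charged per initiator charged, times the share of free monomer converted, divided by the share of initiator spent. The feed ratio is 131 in grey and 60.6 in red.

The second entry is dead chains. Each living end takes one transfer agent, and it still counts as a chain. Transfer agent always equals living ends plus unspent initiator plus a spare of 31.0 µM. I treat step one as over at the start. That is fair in grey, where the half-life of initiator is shorter than the 5.7 min half-life of a living end with transfer agent as charged, and rough in red. The ratio of living ends to transfer agent then falls exponentially from 0.762 to 0.237, which leaves 40.7 µM of transfer agent.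

Dividing step two by step three, the logarithm of the fall in free monomer is 0.234 times that of the fall in transfer agent. Step one adds 0.00762 in grey and 0.0165 in red. So I expect 24.4% converted in grey and 25.1% in red. That gives lengths of 32.0 and 15.2, so grey is longer.

The forecast says grey, with 31 and 13.9, starting from “each chain begun consumes one initiator”. My lengths stand higher than its lengths.

The flask gives grey, with 31.0 in grey and 13.9 in red, as the forecast said. The red length moves by 1.39 with free monomer charged at 0.00543 M or 0.00656 M. The ledger on grey's 23.6% in chains gives 31.0. The neighbour of red charged with 2.5 × 10⁻⁴ M of initiator has a feed ratio of 24.0. At 40 min it holds 62.0% of its free monomer in chains and keeps 3.1% of its initiator. The ledger gives 15.3, and the flask reads 15.3.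

The constants were drawn at random within sensible limits; the flask was simulated.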